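**Retrosynthetic overview**

1. Locants used throughout: ten-membered ring C1 (lactone O–CH) to C10 (ring-fusion CH); C3 carries C14H2OAc, C7 carries C15H3 and OH, C9 carries the angelate; lactone carbons are C11 (α, carrying =C13H2) and C12 (C=O). Late disconnections: C13 methylene and C14 acetate from a bis(silyloxymethyl) precursor (acetylation, then β-elimination), angelate by esterification, C9–OH by hydroxyl-directed reduction of a C9 ketone.
2. Enabling feature: the ring segment O–C7(quaternary)–C8H2–C9–O is a 1,3-dioxygenated (aldol) unit, which is a 2-isoxazoline in disguise. The β-hydroxy ketone is traced to a tricyclic isoxazoline whose temporary N–O bond bridges C7 and C9, and this to an acyclic nitro lactone by an intramolecular nitrile oxide–alkene (3+2) cycloaddition that forms C8–C9 and C7–O at once.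
3. The nitro lactone comes from trans-selective conjugate addition of nitromethane (C9 and, through its oxygen, the C7 hydroxyl) to a butenolide, which is made from an (R)-epoxide, (phenylthio)acetic acid dianion (C11, C12) and formaldehyde (C13) with sulfoxide elimination.
4. The epoxide comes from a Z-alkenyllithium (C3 to C8, C14, C15; from 4-methylpent-4-en-1-ol by oxidation, iodo-Wittig olefination, reduction, silylation) and (R)-epichlorohydrin (C1, C2, C10; source of the C1 stereocentre).
5. Order of ring formation: γ-lactone first (step 6), then the ten-membered carbocycle together with the bridging isoxazoline (step 11); the isoxazoline is opened again in step 12.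

Key step: step 11

Remark: C11 is an sp3 centre from step 6 to step 16 and is destroyed in the last step; where it is drawn undefined the compound is a C11 epimer mixture, where it is drawn defined the trans,trans isomer expected under equilibrating conditions is shown, and either epimer converges on the target.

**Route**

Step 1
Reactants: 1 4-methylpent-4-en-1-ol
Product: 2 4-methylpent-4-enal
Conditions: TEMPO (10 mol %), PhI(OAc)2 (1.1 equiv), CH2Cl2, rt; aq. NaHCO3 wash; dried solution used directly
Reagents that add atoms: none
Why: Oxoammonium-mediated (TEMPO/PhI(OAc)2) oxidation of a primary alcohol should stop at the aldehyde and leave the 1,1-disubstituted alkene untouched.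

Step 2
Reactants: 2 4-methylpent-4-enal; 3 ethyl (triphenylphosphoranylidene)acetate
Product: 5 ethyl (2Z)-2-iodo-6-methylhepta-2,6-dienoate, via iodo ylide 4 (not isolated)
Conditions: 3, N-iodosuccinimide (1.05 equiv), CH2Cl2, −20 °C; then 2, −20 °C to rt
Reagents that add atoms: N-iodosuccinimide, O=C1CCC(=O)N1I
Why: Wittig olefination with the α-iodo stabilised ylide made in the flask by electrophilic iodination of 3 should place the ester trans to the new alkyl chain, so that iodine is cis to C5, which fixes the later cis ring geometry of C3=C4.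

Step 3
Reactants: 5 ethyl (2Z)-2-iodo-6-methylhepta-2,6-dienoate
Product: 6 (2Z)-2-iodo-6-methylhepta-2,6-dien-1-ol
Conditions: iBu2AlH (2.2 equiv), CH2Cl2, −78 °C; aq. KNaC4H4O6
Reagents that add atoms: none
Why: 1,2-Reduction of the enoate with iBu2AlH at low temperature should give the allylic alcohol without touching the vinyl iodide or the alkene geometry.

Step 4
Reactants: 6 (2Z)-2-iodo-6-methylhepta-2,6-dien-1-ol
Product: 7 TBS ether of 6
Conditions: TBSCl, imidazole, DMF, 0 °C to rt
Reagents that add atoms: tert-butyldimethylsilyl chloride, CC(C)(C)[Si](C)(C)Cl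
Why: Standard silylation of a primary alcohol gives an ether that withstands the organolithium and enolate steps that follow.

Step 5
Reactants: 7 TBS ether of 6; 8 (R)-epichlorohydrin
Product: 11 (R)-epoxide carrying the dienyl chain, via alkenyllithium 9 (not isolated), via chlorohydrin 10 (not isolated)
Conditions: t-BuLi (2.1 equiv), Et2O, −78 °C; BF3·OEt2 (1.1 equiv) then 8, −78 °C; aq. NaHCO3; crude 10, NaOH (1 M aq.), THF, rt
Reagents that add atoms: none
Why: Iodine–lithium exchange retains the alkene geometry and the BF3-assisted alkenyllithium opens the epoxide of 8 only at its CH2 terminus, so that base-induced re-closure of the chlorohydrin (epoxide opening and re-closure with epichlorohydrin as linchpin) transfers the stereocentre of 8 unchanged to C1.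

Step 6
Reactants: 11 (R)-epoxide carrying the dienyl chain; 12 (phenylthio)acetic acid
Product: 15 α-phenylthio γ-lactone, via dianion 13 (not isolated), via hydroxy acid 14 (not isolated)
Conditions: 12, LiN(iPr)2 (2 equiv per 12), THF, 0 °C; 11, 0 °C to rt; aq. HCl to pH 3; PPTS (cat.), toluene, 50 °C
Reagents that add atoms: none
Why: The carboxylic acid dianion should open the terminal epoxide at its CH2 carbon (C10) and the γ-hydroxy acid lactonises (epoxide alkylation and lactonisation), which leaves C1 untouched and forms C11 as an inconsequential epimer mixture.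

Step 7
Reactants: 15 α-phenylthio γ-lactone; 16 formaldehyde
Product: 18 α-hydroxymethyl α-phenylthio lactone, via lithium enolate 17 (not isolated)
Conditions: LiN(iPr)2 (1.1 equiv), THF, −78 °C; CH2O (gas, from cracked paraformaldehyde, excess), −78 to −40 °C; AcOH quench
Reagents that add atoms: none
Why: Aldol-type hydroxymethylation of the sulfur-stabilised lactone enolate with monomeric formaldehyde should install C13 at C11, whose configuration is again inconsequential.

Step 8
Reactants: 18 α-hydroxymethyl α-phenylthio lactone
Product: 19 bis-TBS ether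
Conditions: TBSCl, imidazole, DMF, rt
Reagents that add atoms: tert-butyldimethylsilyl chloride, CC(C)(C)[Si](C)(C)Cl
Why: Silylation of the new primary alcohol masks C13–OH as a poor leaving group that survives the basic steps up to the end.

Step 9
Reactants: 19 bis-TBS ether
Product: 21 α-(silyloxymethyl)butenolide, via sulfoxide 20 (not isolated)
Conditions: mCPBA (1.0 equiv), CH2Cl2, −78 °C; then toluene, CaCO3, 110 °C
Reagents that add atoms: none
Why: Sulfur is oxidised much faster than the alkenes at low temperature, and thermal syn-elimination of the sulfoxide (sulfoxide pyrolysis) should take a C10 hydrogen and not one from the oxygen-bearing C13, which gives the endocyclic butenolide.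

Step 10
Reactants: 21 α-(silyloxymethyl)butenolide; 22 nitromethane
Product: 23 all-trans nitro lactone
Conditions: CH3NO2 (10 equiv), DBU (0.2 equiv), THF, 0 °C to rt
Reagents that add atoms: none
Why: Base-catalysed Michael addition of the nitronate should occur anti to the C1 side chain (1,2-induction on a 5-substituted butenolide) and so set C10 trans to C1, while C11 equilibrates to the trans arrangement and is erased in the last step.

Step 11
Reactants: 23 all-trans nitro lactone
Product: 25 bridged isoxazoline, via nitrile oxide 24 (not isolated)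
Conditions: 4-ClC6H4NCO (4 equiv), Et3N (0.3 equiv), toluene, 80 °C; 23 added by syringe pump over 24 h to a final concentration of about 1 mM
Reagents that add atoms: none
Why: O-Carbamoylation of the nitronate by the isocyanate and loss of the carbamic acid (Mukaiyama–Hoshino dehydration) should give nitrile oxide 24, which adds across the 1,1-disubstituted alkene in a concerted (3+2) cycloaddition. The closest known reaction type is the high-dilution intramolecular nitrile oxide–alkene cycloaddition of ω-nitro-1-alkenes to macrocyclic bridged 2-isoxazolines. Two rings close at once: the ten-membered carbocycle through the C8–C9 bond between the dipole carbon and the terminal CH2 (bridged mode, with the normal regiochemistry that places oxygen on the more substituted alkene carbon), and the isoxazoline through the C7–O bond. The only new stereocentre, C7, is controlled by C10: the C=N–O unit should swing to the face of the forming ring that carries C10–H, away from the C11 branch of the lactone, which corresponds to (7S). The step needs the remote alkene to win over the nearer C3=C4 alkene and over bimolecular pathways; the trans C1/C10 ring fusion holds the dipole carbon and the C2 chain on opposite faces of the lactone so that closure onto C3=C4 would demand a trans-fused bicyclo[3.3.0]octane, the cis C3=C4 alkene bends the chain back toward the dipole, and masking the acrylate as CH2OTBS leaves no electron-poor dipolarophile. Slow addition at high dilution should suppress furoxan formation.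

Step 12
Reactants: 25 bridged isoxazoline
Product: 27 β-hydroxy ketone, via hydroxy imine 26 (not isolated)
Conditions: Raney Ni, H2 (1 atm), B(OH)3 (3 equiv), MeOH/H2O (5:1), rt
Reagents that add atoms: water, O
Why: Hydrogenolysis of the isoxazoline N–O bond and boric-acid-buffered hydrolysis of the resulting imine should unmask the aldol without epimerisation at C10, retro-aldol cleavage or reduction of the hindered trisubstituted alkene.

Step 13
Reactants: 27 β-hydroxy ketone
Product: 28 7,9-trans diol
Conditions: Me4NBH(OAc)3 (5 equiv), MeCN/AcOH (1:1), −30 °C; aq. KNaC4H4O6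
Reagents that add atoms: none
Why: In the Evans–Saksena reduction the tertiary C7 hydroxyl binds boron and delivers hydride intramolecularly to the ring face it occupies, which should give the 7,9-trans (1,3-anti) diol with (9R) configuration while the lactone is not reduced.

Step 14
Reactants: 28 7,9-trans diol; 29 angelic acid
Product: 31 C9 angelate, via mixed anhydride 30 (not isolated)
Conditions: 29 (3 equiv), 2,4,6-trichlorobenzoyl chloride (3 equiv), Et3N (3 equiv), toluene, rt; then 28, 75 °C, no DMAP
Reagents that add atoms: none
Why: Yamaguchi-type esterification through the mixed anhydride without nucleophilic catalyst should acylate only the secondary C9 hydroxyl (the tertiary C7 hydroxyl is inert) and avoid isomerisation of the Z-configured acyl group to the tiglate.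

Step 15
Reactants: 31 C9 angelate
Product: 32 C13,C14-diol
Conditions: HF·pyridine, pyridine, THF, 0 °C to rt
Reagents that add atoms: none
Why: Fluoride-mediated desilylation removes both primary TBS ethers under buffered conditions to which the lactone, the angelate and the tertiary alcohol are stable.

Step 16
Reactants: 32 C13,C14-diol
Product: 33 C13,C14-diacetate
Conditions: Ac2O (5 equiv), pyridine, 0 °C to rt
Reagents that add atoms: acetic anhydride, CC(=O)OC(C)=O
Why: Acetylation of the two primary hydroxyls installs the C14 acetate of the target and turns the C13 hydroxyl into a leaving group, while the tertiary hydroxyl does not react without acyl-transfer catalyst.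

Step 17
Reactants: 33 C13,C14-diacetate
Product: 34 target (CNP0270682.1)
Conditions: DBU (1.5 equiv), CH2Cl2, 0 °C
Reagents that add atoms: none
Why: E1cB β-elimination of acetate from the β-acetoxy lactone should form the α-methylene lactone and remove the C11 stereocentre, whereas the C14 acetate and the angelate have no acidic C–H in the β-relationship and stay.

**Compound list**

1 | 4-methylpent-4-en-1-ol | C=C(C)CCCO | starting material
2 | 4-methylpent-4-enal | C=C(C)CCC=O | intermediate
3 | ethyl (triphenylphosphoranylidene)acetate | CCOC(=O)C=P(c1ccccc1)(c1ccccc1)c1ccccc1 | starting material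
4 | ethyl iodo(triphenylphosphoranylidene)acetate | CCOC(=O)C(I)=P(c1ccccc1)(c1ccccc1)c1ccccc1 | intermediate (not isolated)
5 | ethyl (2Z)-2-iodo-6-methylhepta-2,6-dienoate | CCOC(=O)/C(I)=C/CCC(C)=C | intermediate
6 | (2Z)-2-iodo-6-methylhepta-2,6-dien-1-ol | OC/C(I)=C/CCC(C)=C | intermediate
7 | tert-butyl{[(2Z)-2-iodo-6-methylhepta-2,6-dien-1-yl]oxy}dimethylsilane | CC(C)(C)[Si](C)(C)OC/C(I)=C/CCC(C)=C | intermediate
8 | (R)-epichlorohydrin, (2R)-2-(chloromethyl)oxirane | ClC[C@H]1CO1 | starting material
9 | alkenyllithium from 7 (lithium in place of iodine, alkene geometry retained, Li cis to C5) | CC(C)(C)[Si](C)(C)OC/C([Li])=C/CCC(C)=C | intermediate (not isolated)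
10 | (2R,4E)-4-[(tert-butyldimethylsilyloxy)methyl]-1-chloro-8-methylnona-4,8-dien-2-ol | C=C(C)CC/C=C(/CO[Si](C)(C)C(C)(C)C)C[C@@H](O)CCl | intermediate (not isolated)
11 | (2R)-2-{(2E)-2-[(tert-butyldimethylsilyloxy)methyl]-6-methylhepta-2,6-dien-1-yl}oxirane | C=C(C)CC/C=C(/CO[Si](C)(C)C(C)(C)C)C[C@@H]1CO1 | intermediate
12 | (phenylthio)acetic acid | OC(=O)CSc1ccccc1 | starting material
13 | dilithium dianion of 12 (carboxylate and α-carbanion) | [Li]OC(=O)C([Li])Sc1ccccc1 | intermediate (not isolated)
14 | (4R,6E)-6-[(tert-butyldimethylsilyloxy)methyl]-4-hydroxy-10-methyl-2-(phenylthio)undeca-6,10-dienoic acid, C2 epimers | C=C(C)CC/C=C(/CO[Si](C)(C)C(C)(C)C)C[C@@H](O)CC(Sc1ccccc1)C(=O)O | intermediate (not isolated)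
15 | (5R)-5-{(2E)-2-[(tert-butyldimethylsilyloxy)methyl]-6-methylhepta-2,6-dien-1-yl}-3-(phenylthio)oxolan-2-one, C3 epimers | C=C(C)CC/C=C(/CO[Si](C)(C)C(C)(C)C)C[C@@H]1CC(Sc2ccccc2)C(=O)O1 | intermediate
16 | formaldehyde (monomer, cracked from paraformaldehyde) | C=O | starting material
17 | lithium enolate of 15 | C=C(C)CC/C=C(/CO[Si](C)(C)C(C)(C)C)C[C@@H]1CC(Sc2ccccc2)=C(O[Li])O1 | intermediate (not isolated)
18 | (5R)-5-{(2E)-2-[(tert-butyldimethylsilyloxy)methyl]-6-methylhepta-2,6-dien-1-yl}-3-(hydroxymethyl)-3-(phenylthio)oxolan-2-one, C3 epimers | C=C(C)CC/C=C(/CO[Si](C)(C)C(C)(C)C)C[C@@H]1CC(CO)(Sc2ccccc2)C(=O)O1 | intermediate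
19 | TBS ether of 18 at the new hydroxymethyl group, C3 epimers | C=C(C)CC/C=C(/CO[Si](C)(C)C(C)(C)C)C[C@@H]1CC(CO[Si](C)(C)C(C)(C)C)(Sc2ccccc2)C(=O)O1 | intermediate
20 | S-oxide (sulfoxide) of 19, epimers at C3 and sulfur | C=C(C)CC/C=C(/CO[Si](C)(C)C(C)(C)C)C[C@@H]1CC(CO[Si](C)(C)C(C)(C)C)(S(=O)c2ccccc2)C(=O)O1 | intermediate (not isolated)
21 | (5R)-3-[(tert-butyldimethylsilyloxy)methyl]-5-{(2E)-2-[(tert-butyldimethylsilyloxy)methyl]-6-methylhepta-2,6-dien-1-yl}furan-2(5H)-one | C=C(C)CC/C=C(/CO[Si](C)(C)C(C)(C)C)C[C@@H]1C=C(CO[Si](C)(C)C(C)(C)C)C(=O)O1 | intermediate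
22 | nitromethane | C[N+](=O)[O-] | starting material
23 | (3R,4R,5R)-3-[(tert-butyldimethylsilyloxy)methyl]-5-{(2E)-2-[(tert-butyldimethylsilyloxy)methyl]-6-methylhepta-2,6-dien-1-yl}-4-(nitromethyl)oxolan-2-one (all-trans) | C=C(C)CC/C=C(/CO[Si](C)(C)C(C)(C)C)C[C@H]1OC(=O)[C@@H](CO[Si](C)(C)C(C)(C)C)[C@@H]1C[N+](=O)[O-] | intermediate
24 | nitrile oxide from 23 (C≡N→O in place of CH2NO2) | C=C(C)CC/C=C(/CO[Si](C)(C)C(C)(C)C)C[C@H]1OC(=O)[C@@H](CO[Si](C)(C)C(C)(C)C)[C@@H]1C#[N+][O-] | intermediate (not isolated)
25 | bridged isoxazoline: ten-membered carbocycle with cis C3=C4, trans-fused γ-lactone at C1/C10, C7–O–N=C9 bridge, CH2OTBS on C3 and on C11, CH3 on C7; (1R,7S,10R,11R) | CC(C)(C)[Si](C)(C)OC[C@@H]1C(=O)O[C@@H]2C/C(CO[Si](C)(C)C(C)(C)C)=C\CC[C@@]3(C)CC(=NO3)[C@@H]12 | intermediate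
26 | β-hydroxy imine: as 25 with the N–O bond cleaved (C7–OH, C9=NH); (1R,7S,10R,11R) | CC(C)(C)[Si](C)(C)OC[C@@H]1C(=O)O[C@@H]2C/C(CO[Si](C)(C)C(C)(C)C)=C\CC[C@](C)(O)CC(=N)[C@@H]12 | intermediate (not isolated)
27 | β-hydroxy ketone: C9 ketone, C7 tertiary alcohol, otherwise as 25; (1R,7S,10S,11R), spatial arrangement unchanged | CC(C)(C)[Si](C)(C)OC[C@@H]1C(=O)O[C@@H]2C/C(CO[Si](C)(C)C(C)(C)C)=C\CC[C@](C)(O)CC(=O)[C@@H]12 | intermediate
28 | 7,9-trans diol: C9 secondary alcohol; (1R,7S,9R,10R,11R), spatial arrangement at C10 unchanged | CC(C)(C)[Si](C)(C)OC[C@@H]1C(=O)O[C@@H]2C/C(CO[Si](C)(C)C(C)(C)C)=C\CC[C@](C)(O)C[C@@H](O)[C@@H]12 | intermediate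
29 | angelic acid, (2Z)-2-methylbut-2-enoic acid | C/C=C(/C)C(=O)O | starting material
30 | angelic 2,4,6-trichlorobenzoic anhydride | C/C=C(/C)C(=O)OC(=O)c1c(Cl)cc(Cl)cc1Cl | intermediate (not isolated)
31 | C9 angelate of 28; (1R,7S,9R,10S,11R) | CC(C)(C)[Si](C)(C)OC[C@@H]1C(=O)O[C@@H]2C/C(CO[Si](C)(C)C(C)(C)C)=C\CC[C@](C)(O)C[C@@H](OC(=O)/C(C)=C\C)[C@@H]12 | intermediate
32 | C13,C14-diol: 31 with both silyl ethers removed | OC[C@@H]1C(=O)O[C@@H]2C/C(CO)=C\CC[C@](C)(O)C[C@@H](OC(=O)/C(C)=C\C)[C@@H]12 | intermediate
33 | C13,C14-diacetate of 32 | CC(=O)OC[C@@H]1C(=O)O[C@@H]2C/C(COC(C)=O)=C\CC[C@](C)(O)C[C@@H](OC(=O)/C(C)=C\C)[C@@H]12 | intermediate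
34 | CNP0270682.1: α-methylene trans-lactone, C14 acetate, C7 tertiary alcohol, C9 angelate, cis C3=C4; (1R,7S,9R,10S) | C=C1C(=O)O[C@@H]2C/C(COC(C)=O)=C\CC[C@](C)(O)C[C@@H](OC(=O)/C(C)=C\C)[C@@H]12 | target

**Totals**

Total step count: 17. Longest linear sequence: 17 steps (from 1).

**Three steps most likely to fail**

First risk, step 11 (the key cycloaddition). The medium-ring closure may lose to bimolecular consumption of the free nitrile oxide (furoxan dimerisation, oligomeric cycloadducts), or the dipole may add to the wrong alkene face. The fallback never liberates the nitrile oxide; it sets out from 23 and comes back to the route at 25. Silylation of 23 (Me3SiCl, Et3N, toluene, rt) should give the trimethylsilyl nitronate F1, a dipole that cannot dimerise. Heating the trimethylsilyl nitronate F1 under dilution (toluene, 80 to 110 °C) should bring about the intramolecular silyl nitronate–alkene cycloaddition, through a bent and more product-like transition state, and give the N-(trimethylsilyloxy)isoxazolidine F2. Treatment of the N-(trimethylsilyloxy)isoxazolidine F2 with TsOH (cat.) should then eliminate trimethylsilanol and give 25.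

Second risk, step 13 (the directed reduction). The hindered tertiary hydroxyl may exchange onto boron too slowly, so that the ketone is reduced from the ring periphery with poor or reversed facial selectivity. The fallback takes the other diol on purpose and corrects C9 during esterification; it sets out from 27 and comes back to the route at 31, so that it replaces step 14 as well. Chelation-controlled Narasaka–Prasad reduction of 27 (Et2BOMe, NaBH4, THF/MeOH, −78 °C) should give the 7,9-cis diol F3. Mitsunobu esterification of the 7,9-cis diol F3 with 29 (PPh3, DIAD, toluene, 0 °C to rt) should invert C9 while installing the angelate and give 31.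

Third risk, step 14 (the angelate esterification). Acyl transfer to the hindered C9 hydroxyl is slow, and the angeloyl group may isomerise to the tigloyl group before it is transferred. The fallback builds the Z-alkene on the ester; it sets out from 28 and comes back to the route at 31. Acylation of 28 with 2-[bis(2,2,2-trifluoroethoxy)phosphoryl]propanoic acid (DCC, DMAP cat., CH2Cl2) should give the phosphonopropanoate F4. Still–Gennari olefination of the phosphonopropanoate F4 with acetaldehyde (KN(SiMe3)2 (1.0 equiv), 18-crown-6, THF, −78 °C) should then give the Z-configured 2-methylbut-2-enoate 31.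

Further compounds
F1 | step 11 | trimethylsilyl nitronate of 23 | C=C(C)CC/C=C(/CO[Si](C)(C)C(C)(C)C)C[C@H]1OC(=O)[C@@H](CO[Si](C)(C)C(C)(C)C)[C@@H]1C=[N+]([O-])O[Si](C)(C)C
F2 | step 11 | N-(trimethylsilyloxy)isoxazolidine, the saturated N-silyloxy analogue of 25 (C9 configuration undefined) | CC(C)(C)[Si](C)(C)OC[C@@H]1C(=O)O[C@@H]2C/C(CO[Si](C)(C)C(C)(C)C)=C\CC[C@@]3(C)CC(N(O[Si](C)(C)C)O3)[C@@H]12
F3 | step 13 | 7,9-cis diol, C9 epimer of 28; (1R,7S,9S,10R,11R) | CC(C)(C)[Si](C)(C)OC[C@@H]1C(=O)O[C@@H]2C/C(CO[Si](C)(C)C(C)(C)C)=C\CC[C@](C)(O)C[C@H](O)[C@@H]12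
F4 | step 14 | C9 2-[bis(2,2,2-trifluoroethoxy)phosphoryl]propanoate of 28 (epimers at the phosphonate carbon) | CC(C)(C)[Si](C)(C)OC[C@@H]1C(=O)O[C@@H]2C/C(CO[Si](C)(C)C(C)(C)C)=C\CC[C@](C)(O)C[C@@H](OC(=O)C(C)P(=O)(OCC(F)(F)F)OCC(F)(F)F)[C@@H]12
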